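**Retrosynthetic overview**

1. Labels: ring A = acetyl ring, ring B = isobutyryl ring, ring C = central ring; each side ring is numbered C1' (bridge CH2), C2' (OH), C3' (CH3), C4' (OCH3), C5' (acyl), C6' (OH). The target comes from hexabenzyl ether 32 by hydrogenolysis, and the C5' acetyl of ring A from a C5' iodide by Stille coupling.
2. Ring A is the only ring built, and it is built last. Its adjacent C3'–CH3/C4'–OCH3 pair is the two alkyne carbons of 1-methoxypropyne, set between the ketene carbonyl carbon (C2'–OH) and C5' of 3-benzyloxy-4-(arylmethyl)cyclobutenone 21, which supplies C1' with the bridge CH2, C6'–O, C5'–H and C2'. C2'–C3' and C4'–C5' form by [2+2] addition; C1'–C2' closes by 6π-electrocyclisation.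
3. Cyclobutenone 21 comes from the ring C–ring B propanoic acid 16 by ketene/ethoxyethyne [2+2] cycloaddition and ethoxy-to-benzyloxy exchange.
4. Acid 16 comes from a dihydrocoumarin (phloroglucinol + acrylic acid) that hides the chain and one phenol: acylation with (R)-2-methylbutanoyl chloride, Friedel–Crafts benzylation with ring B benzylic alcohol 7, then lactone opening and benzylation.
5. Alcohol 7 comes from 2,4,6-trihydroxytoluene by formylation, O-methylation para to the formyl group, acylation, benzylation and reduction. Rings B and C are bought as benzene rings; ring A is formed in step 15.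

Key step: step 15

Assumptions: the acylation of step 8 is drawn at C8 of the chromanone; a C6 isomer would converge at 15, because all three ring C oxygens end as benzyl ethers. The ring stereocentres of 20, 21, 26 and 28 are not controlled and vanish when ring A becomes aromatic, so these compounds are epimer mixtures and that centre is left undefined in their SMILES.

Abbreviations: Bn = benzyl. ArB = 2,6-bis(benzyloxy)-4-methoxy-3-methyl-5-(2-methylpropanoyl)phenyl (protected ring B, bonded through C1'). ArC = 2,4,6-tris(benzyloxy)-3-[(ArB)methyl]-5-[(2R)-2-methylbutanoyl]phenyl (protected ring C carrying ring B).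

**Route**

Step 1
Reactants: 1 methylphloroglucinol (2,4,6-trihydroxytoluene)
Product: 3 aldehyde 2,4,6-trihydroxy-3-methylbenzaldehyde, via aryl iminium chloride 2 (not isolated)
Conditions: POCl3, DMF, EtOAc, 0 °C to rt; then H2O, 60 °C
Reagents that add atoms: N,N-dimethylformamide (CN(C)C=O); water (O)
Why: Vilsmeier–Haack formylation; the two open ring carbons of 1 are equivalent and the iminium salt 2 deactivates the ring against a second attack before hydrolysis frees the aldehyde.

Step 2
Reactants: 3 aldehyde 2,4,6-trihydroxy-3-methylbenzaldehyde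
Product: 4 aldehyde 2,6-dihydroxy-4-methoxy-3-methylbenzaldehyde
Conditions: Me2SO4 (1.0 equiv), K2CO3 (1.0 equiv), acetone, 0 °C to rt
Reagents that add atoms: dimethyl sulfate (COS(=O)(=O)OC)
Why: Selective Williamson O-methylation; the hydroxyl para to the formyl group is the only one not hydrogen-bonded to the carbonyl and is the most acidic, so one equivalent of base and a hard methylating agent should alkylate it first, which fixes C4'–OCH3 of ring B.

Step 3
Reactants: 4 aldehyde 2,6-dihydroxy-4-methoxy-3-methylbenzaldehyde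
Product: 5 keto aldehyde 2,6-dihydroxy-4-methoxy-3-methyl-5-(2-methylpropanoyl)benzaldehyde
Conditions: i-PrCOCl, AlCl3, CH2Cl2/PhNO2, 0 °C to rt
Reagents that add atoms: isobutyryl chloride (CC(C)C(Cl)=O)
Why: Friedel–Crafts acylation at the single open ring carbon, which lies ortho to OCH3 and OH and para to OH; working at or below room temperature should spare the methyl ether from chelation-assisted cleavage.

Step 4
Reactants: 5 keto aldehyde 2,6-dihydroxy-4-methoxy-3-methyl-5-(2-methylpropanoyl)benzaldehyde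
Product: 6 (ArB)carbaldehyde, 2,6-bis(benzyloxy)-4-methoxy-3-methyl-5-(2-methylpropanoyl)benzaldehyde
Conditions: BnBr, K2CO3, Bu4NI (cat.), DMF, 60 °C
Reagents that add atoms: benzyl bromide (BrCc1ccccc1)
Why: Williamson benzylation of both chelated phenols in a dipolar aprotic solvent, where the fully substituted ring leaves O-alkylation as the productive pathway.

Step 5
Reactants: 6 (ArB)carbaldehyde
Product: 7 (ArB)methanol, [2,6-bis(benzyloxy)-4-methoxy-3-methyl-5-(2-methylpropanoyl)phenyl]methanol
Conditions: NaBH4, THF/MeOH, −10 °C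
Reagents that add atoms: none
Why: Chemoselective borohydride reduction; the aldehyde should react far faster than the isopropyl aryl ketone flanked by two ortho substituents.

Step 6
Reactants: 8 phloroglucinol
Product: 9 lactone 5,7-dihydroxychroman-2-one
Conditions: acrylic acid, Amberlyst 15, toluene/1,4-dioxane, 100 °C
Reagents that add atoms: acrylic acid (C=CC(=O)O)
Why: Acid-catalysed Friedel–Crafts conjugate addition of the arene to acrylic acid followed by lactonisation, a known dihydrocoumarin synthesis; the lactone stores the three-carbon chain and masks one phenol.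

Step 7
Reactants: 10 (R)-2-methylbutanoic acid
Product: 11 (R)-2-methylbutanoyl chloride
Conditions: (COCl)2, DMF (cat.), CH2Cl2, 0 °C to rt
Reagents that add atoms: oxalyl chloride (ClC(=O)C(Cl)=O)
Why: Acid chloride formation through the chloroiminium catalyst at or below room temperature, conditions under which the alpha-branched acyl chloride should not enolise, so the R centre is carried over unchanged.

Step 8
Reactants: 9 lactone 5,7-dihydroxychroman-2-one; 11 (R)-2-methylbutanoyl chloride
Product: 12 acyl lactone 5,7-dihydroxy-8-[(2R)-2-methylbutanoyl]chroman-2-one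
Conditions: AlCl3, CH2Cl2/PhNO2, 0 °C to rt
Reagents that add atoms: none
Why: Friedel–Crafts acylation at C8, ortho to the C7 hydroxyl and para to the C5 hydroxyl; the one stereocentre of the target enters here from the chiral pool and is not touched, because the acylium ion is consumed at low temperature without ketene formation.

Step 9
Reactants: 7 (ArB)methanol; 12 acyl lactone 5,7-dihydroxy-8-[(2R)-2-methylbutanoyl]chroman-2-one
Product: 13 ring B–ring C lactone 6-[(ArB)methyl]-5,7-dihydroxy-8-[(2R)-2-methylbutanoyl]chroman-2-one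
Conditions: TsOH·H2O (10 mol %), CH2Cl2/HFIP, 0 °C to rt
Reagents that add atoms: none
Why: Friedel–Crafts benzylation; acid ionises the trialkoxybenzylic alcohol to a stabilised cation that should be captured by the only open ring carbon of 12, between two hydroxyls, and the ether-protected ring B cannot leave again through a quinone methide.

Step 10
Reactants: 13 ring B–ring C lactone
Product: 15 benzyl 3-(ArC)propanoate, via hydroxy ester 14 (not isolated)
Conditions: BnOH, Cs2CO3, DMF, rt; then BnBr, Bu4NI (cat.), 40 °C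
Reagents that add atoms: benzyl alcohol (OCc1ccccc1); benzyl bromide (BrCc1ccccc1)
Why: Carbonate-mediated alcoholysis of the aryl lactone (an activated ester) frees the third phenoxide, and Williamson benzylation then caps all three ring C oxygens; the carbonate base should be too weak to enolise the hindered ketone.

Step 11
Reactants: 15 benzyl 3-(ArC)propanoate
Product: 16 3-(ArC)propanoic acid
Conditions: LiOH·H2O, THF/MeOH/H2O, 0 °C to rt; then aq. HCl to pH 3
Reagents that add atoms: lithium hydroxide ([Li+].[OH-])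
Why: Saponification of an unhindered primary-alkyl ester, which should be fast at low temperature, whereas the ketone with two ortho substituents and a tertiary alpha C–H enolises much more slowly, so the R centre should be kept.

Step 12
Reactants: 16 3-(ArC)propanoic acid; 17 ethoxyethyne
Product: 20 3-ethoxy-4-[(ArC)methyl]cyclobut-2-en-1-one (both C4 epimers), via acid chloride 18 (not isolated), via ketene 19 (not isolated)
Conditions: (COCl)2, DMF (cat.), CH2Cl2, 0 °C; evaporate; then slow addition to 17 (5 equiv), Et3N, CH2Cl2, 0 °C to rt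
Reagents that add atoms: none
Why: Dehydrochlorination of the acid chloride gives the monosubstituted ketene, which undergoes the known ketene–ynol ether [2+2] cycloaddition with the unsubstituted alkyne carbon bonding to the ketene carbonyl carbon, so the arylmethyl group ends on C4 next to the ethoxy carbon; slow addition into excess alkyne should suppress ketene dimerisation, and the new C4 centre needs no control.

Step 13
Reactants: 20 3-ethoxy-4-[(ArC)methyl]cyclobut-2-en-1-one
Product: 21 3-(benzyloxy)-4-[(ArC)methyl]cyclobut-2-en-1-one (both C4 epimers)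
Conditions: BnOH (10 equiv), PPTS (10 mol %), toluene, rt, reduced pressure
Reagents that add atoms: benzyl alcohol (OCc1ccccc1)
Why: Acid-catalysed addition–elimination (transetherification) of a vinylogous ester, driven by removal of ethanol; the arylmethyl carbon stays flanked by the carbonyl and the alkoxy carbon, because a 1,3-oxygen transposition gives the same constitution and a double-bond shift onto C4 would need a cyclobutadiene-type intermediate.

Step 14
Reactants: 22 chloroacetaldehyde dimethyl acetal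
Product: 24 1-methoxyprop-1-yne, via sodium methoxyethynide 23 (not isolated)
Conditions: NaNH2 (3 equiv), liquid NH3, −33 °C; then MeI; distillation
Reagents that add atoms: iodomethane (CI)
Why: Twofold amide-induced elimination (methanol, then HCl) of the chloroacetal gives the sodium alkoxyacetylide, which is C-methylated, the standard route to 1-alkoxyalk-1-ynes.

Step 15
Reactants: 21 3-(benzyloxy)-4-[(ArC)methyl]cyclobut-2-en-1-one; 24 1-methoxyprop-1-yne
Product: 29 ring A phenol 2-[(ArC)methyl]-3-(benzyloxy)-5-methoxy-6-methylphenol, via vinylketene 25 (not isolated), via vinylcyclobutenone 26 (not isolated), via dienylketene 27 (not isolated), via cyclohexadienone 28 (not isolated)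
Conditions: 24 (3 equiv), toluene, sealed tube, 80 °C then 110 °C
Reagents that add atoms: none
Why: Heating opens 21 by 4π-electrocyclic cleavage of the future C1'–C2' bond (arylmethyl group turning outward) to vinylketene 25, whose ketene C=C adds 24 in a thermal [2+2] step, the methyl-bearing alkyne carbon bonding to the ketene carbonyl carbon (new C2'–C3') and the methoxy-bearing carbon to the ketene alpha carbon (new C4'–C5'), to give 26. A second 4π opening gives dienylketene 27, and ring A closes by thermal disrotatory 6π-electrocyclisation that re-forms C1'–C2' (28), followed by tautomerisation to the phenol. The closest known reaction type is the Danheiser benzannulation of cyclobutenones with ynol ethers, which gives resorcinol monoethers with this oxygen pattern. No stereocentre is created that survives: the C4 centre of 21 and the sp3 centres of 26 and 28 all become aromatic carbons, so both epimers of 21 converge. The one selectivity needed is the orientation of the alkyne in the [2+2] step, and it is secured by the polarity of the ynol ether (nucleophilic beta carbon, electrophilic ketene carbonyl carbon), which places CH3 next to the new hydroxyl and OCH3 next to C5'–H. An excess of 24, which has no beta hydrogen for a retro-ene loss of alkene, and moderate dilution should keep the ketenes from dimerising or acylating the product phenol.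

Step 16
Reactants: 29 ring A phenol
Product: 30 iodide 2-[(ArC)methyl]-3-(benzyloxy)-4-iodo-5-methoxy-6-methylphenol
Conditions: NIS, CH2Cl2, 0 °C, dark
Reagents that add atoms: N-iodosuccinimide (O=C1CCC(=O)N1I)
Why: Electrophilic aromatic iodination at C5', the only unsubstituted aromatic carbon of the trimer core, para to the free phenol and ortho to two ether oxygens.

Step 17
Reactants: 30 iodide
Product: 32 ring A methyl ketone 1-{3-[(ArC)methyl]-2-(benzyloxy)-4-hydroxy-6-methoxy-5-methylphenyl}ethan-1-one, via enol ether 31 (not isolated)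
Conditions: CH2=C(OEt)SnBu3, Pd(PPh3)4 (10 mol %), CuI, CsF, DMF, 60 °C; then 1 M HCl, THF, rt
Reagents that add atoms: tributyl(1-ethoxyvinyl)stannane (CCCC[Sn](CCCC)(CCCC)C(=C)OCC); water (O)
Why: Stille coupling with a masked acetyl group on zerovalent palladium, with CuI and fluoride to speed transmetalation at the carbon flanked by two alkoxy groups, then mild acid hydrolysis of the enol ether; these near-neutral conditions spare the benzyl ethers, the other ketones and the R centre.

Step 18
Reactants: 32 ring A methyl ketone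
Product: 33 target CNP0169975.1
Conditions: H2 (1 atm), 10% Pd/C, EtOAc/MeOH, rt
Reagents that add atoms: none
Why: Hydrogenolysis of six aryl benzyl ethers; the three hindered, hydrogen-bonded ortho-hydroxyaryl ketones and the diarylmethane bridges should not be reduced at 1 atm, and the neutral medium leaves the R centre intact.

**Compound list**

1 | 2,4,6-trihydroxytoluene | Cc1c(O)cc(O)cc1O | starting material
2 | [(2,4,6-trihydroxy-3-methylphenyl)methylidene]dimethylammonium chloride | C[N+](C)=Cc1c(O)c(C)c(O)cc1O.[Cl-] | intermediate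
3 | 2,4,6-trihydroxy-3-methylbenzaldehyde | O=Cc1c(O)c(C)c(O)cc1O | intermediate
4 | 2,6-dihydroxy-4-methoxy-3-methylbenzaldehyde | O=Cc1c(O)c(C)c(OC)cc1O | intermediate
5 | 2,6-dihydroxy-4-methoxy-3-methyl-5-(2-methylpropanoyl)benzaldehyde | O=Cc1c(O)c(C)c(OC)c(C(=O)C(C)C)c1O | intermediate
6 | 2,6-bis(benzyloxy)-4-methoxy-3-methyl-5-(2-methylpropanoyl)benzaldehyde | O=Cc1c(OCc2ccccc2)c(C)c(OC)c(C(=O)C(C)C)c1OCc1ccccc1 | intermediate
7 | [2,6-bis(benzyloxy)-4-methoxy-3-methyl-5-(2-methylpropanoyl)phenyl]methanol | OCc1c(OCc2ccccc2)c(C)c(OC)c(C(=O)C(C)C)c1OCc1ccccc1 | intermediate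
8 | phloroglucinol | Oc1cc(O)cc(O)c1 | starting material
9 | 5,7-dihydroxychroman-2-one | O=C1CCc2c(O)cc(O)cc2O1 | intermediate
10 | (R)-2-methylbutanoic acid | CC[C@@H](C)C(=O)O | starting material
11 | (R)-2-methylbutanoyl chloride | CC[C@@H](C)C(Cl)=O | intermediate
12 | 5,7-dihydroxy-8-[(2R)-2-methylbutanoyl]chroman-2-one | CC[C@@H](C)C(=O)c1c(O)cc(O)c2c1OC(=O)CC2 | intermediate
13 | 6-[(ArB)methyl]-5,7-dihydroxy-8-[(2R)-2-methylbutanoyl]chroman-2-one | CC[C@@H](C)C(=O)c1c(O)c(Cc2c(OCc3ccccc3)c(C)c(OC)c(C(=O)C(C)C)c2OCc2ccccc2)c(O)c2c1OC(=O)CC2 | intermediate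
14 | benzyl 3-{3-[(ArB)methyl]-2,4,6-trihydroxy-5-[(2R)-2-methylbutanoyl]phenyl}propanoate | CC[C@@H](C)C(=O)c1c(O)c(Cc2c(OCc3ccccc3)c(C)c(OC)c(C(=O)C(C)C)c2OCc2ccccc2)c(O)c(CCC(=O)OCc2ccccc2)c1O | intermediate
15 | benzyl 3-(ArC)propanoate | CC[C@@H](C)C(=O)c1c(OCc2ccccc2)c(CCC(=O)OCc2ccccc2)c(OCc2ccccc2)c(Cc2c(OCc3ccccc3)c(C)c(OC)c(C(=O)C(C)C)c2OCc2ccccc2)c1OCc1ccccc1 | intermediate
16 | 3-(ArC)propanoic acid | CC[C@@H](C)C(=O)c1c(OCc2ccccc2)c(CCC(=O)O)c(OCc2ccccc2)c(Cc2c(OCc3ccccc3)c(C)c(OC)c(C(=O)C(C)C)c2OCc2ccccc2)c1OCc1ccccc1 | intermediate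
17 | ethoxyethyne | CCOC#C | starting material
18 | 3-(ArC)propanoyl chloride | CC[C@@H](C)C(=O)c1c(OCc2ccccc2)c(CCC(=O)Cl)c(OCc2ccccc2)c(Cc2c(OCc3ccccc3)c(C)c(OC)c(C(=O)C(C)C)c2OCc2ccccc2)c1OCc1ccccc1 | intermediate
19 | 3-(ArC)prop-1-en-1-one (arylmethylketene) | CC[C@@H](C)C(=O)c1c(OCc2ccccc2)c(CC=C=O)c(OCc2ccccc2)c(Cc2c(OCc3ccccc3)c(C)c(OC)c(C(=O)C(C)C)c2OCc2ccccc2)c1OCc1ccccc1 | intermediate
20 | 3-ethoxy-4-[(ArC)methyl]cyclobut-2-en-1-one, both C4 epimers | CC[C@@H](C)C(=O)c1c(OCc2ccccc2)c(CC2C(=O)C=C2OCC)c(OCc2ccccc2)c(Cc2c(OCc3ccccc3)c(C)c(OC)c(C(=O)C(C)C)c2OCc2ccccc2)c1OCc1ccccc1 | intermediate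
21 | 3-(benzyloxy)-4-[(ArC)methyl]cyclobut-2-en-1-one, both C4 epimers | CC[C@@H](C)C(=O)c1c(OCc2ccccc2)c(CC2C(=O)C=C2OCc2ccccc2)c(OCc2ccccc2)c(Cc2c(OCc3ccccc3)c(C)c(OC)c(C(=O)C(C)C)c2OCc2ccccc2)c1OCc1ccccc1 | intermediate
22 | chloroacetaldehyde dimethyl acetal | COC(CCl)OC | starting material
23 | sodium methoxyethynide | [Na+].[C-]#COC | intermediate
24 | 1-methoxyprop-1-yne | CC#COC | intermediate
25 | (3Z)-3-(benzyloxy)-5-(ArC)penta-1,3-dien-1-one | CC[C@@H](C)C(=O)c1c(OCc2ccccc2)c(C/C=C(\OCc2ccccc2)C=C=O)c(OCc2ccccc2)c(Cc2c(OCc3ccccc3)c(C)c(OC)c(C(=O)C(C)C)c2OCc2ccccc2)c1OCc1ccccc1 | intermediate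
26 | 4-[(1Z)-1-(benzyloxy)-3-(ArC)prop-1-en-1-yl]-3-methoxy-2-methylcyclobut-2-en-1-one, both C4 epimers | CC[C@@H](C)C(=O)c1c(OCc2ccccc2)c(C/C=C(\OCc2ccccc2)C2C(=O)C(C)=C2OC)c(OCc2ccccc2)c(Cc2c(OCc3ccccc3)c(C)c(OC)c(C(=O)C(C)C)c2OCc2ccccc2)c1OCc1ccccc1 | intermediate
27 | (3E,5Z)-5-(benzyloxy)-3-methoxy-2-methyl-7-(ArC)hepta-1,3,5-trien-1-one | CC[C@@H](C)C(=O)c1c(OCc2ccccc2)c(C/C=C(\OCc2ccccc2)/C=C(/OC)C(C)=C=O)c(OCc2ccccc2)c(Cc2c(OCc3ccccc3)c(C)c(OC)c(C(=O)C(C)C)c2OCc2ccccc2)c1OCc1ccccc1 | intermediate
28 | 6-[(ArC)methyl]-5-(benzyloxy)-3-methoxy-2-methylcyclohexa-2,4-dien-1-one, both C6 epimers | CC[C@@H](C)C(=O)c1c(OCc2ccccc2)c(CC2C(=O)C(C)=C(OC)C=C2OCc2ccccc2)c(OCc2ccccc2)c(Cc2c(OCc3ccccc3)c(C)c(OC)c(C(=O)C(C)C)c2OCc2ccccc2)c1OCc1ccccc1 | intermediate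
29 | 2-[(ArC)methyl]-3-(benzyloxy)-5-methoxy-6-methylphenol | CC[C@@H](C)C(=O)c1c(OCc2ccccc2)c(Cc2c(O)c(C)c(OC)cc2OCc2ccccc2)c(OCc2ccccc2)c(Cc2c(OCc3ccccc3)c(C)c(OC)c(C(=O)C(C)C)c2OCc2ccccc2)c1OCc1ccccc1 | intermediate
30 | 2-[(ArC)methyl]-3-(benzyloxy)-4-iodo-5-methoxy-6-methylphenol | CC[C@@H](C)C(=O)c1c(OCc2ccccc2)c(Cc2c(O)c(C)c(OC)c(I)c2OCc2ccccc2)c(OCc2ccccc2)c(Cc2c(OCc3ccccc3)c(C)c(OC)c(C(=O)C(C)C)c2OCc2ccccc2)c1OCc1ccccc1 | intermediate
31 | 2-[(ArC)methyl]-3-(benzyloxy)-4-(1-ethoxyethenyl)-5-methoxy-6-methylphenol | CC[C@@H](C)C(=O)c1c(OCc2ccccc2)c(Cc2c(O)c(C)c(OC)c(C(=C)OCC)c2OCc2ccccc2)c(OCc2ccccc2)c(Cc2c(OCc3ccccc3)c(C)c(OC)c(C(=O)C(C)C)c2OCc2ccccc2)c1OCc1ccccc1 | intermediate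
32 | 1-{3-[(ArC)methyl]-2-(benzyloxy)-4-hydroxy-6-methoxy-5-methylphenyl}ethan-1-one | CC[C@@H](C)C(=O)c1c(OCc2ccccc2)c(Cc2c(O)c(C)c(OC)c(C(C)=O)c2OCc2ccccc2)c(OCc2ccccc2)c(Cc2c(OCc3ccccc3)c(C)c(OC)c(C(=O)C(C)C)c2OCc2ccccc2)c1OCc1ccccc1 | intermediate
33 | (2R)-1-{3-[(3-acetyl-2,6-dihydroxy-4-methoxy-5-methylphenyl)methyl]-5-{[2,6-dihydroxy-4-methoxy-3-methyl-5-(2-methylpropanoyl)phenyl]methyl}-2,4,6-trihydroxyphenyl}-2-methylbutan-1-one (CNP0169975.1) | CC[C@@H](C)C(=O)c1c(O)c(Cc2c(O)c(C)c(OC)c(C(C)=O)c2O)c(O)c(Cc2c(O)c(C)c(OC)c(C(=O)C(C)C)c2O)c1O | target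

**Step count and risks**

Total step count: 18. Longest linear sequence: 14 steps (steps 1–5, 9–13 and 15–18).

Steps most likely to fail:

1. Step 15. The ketene intermediates may be diverted (dimerisation, acylation of the product phenol), or the alkoxycyclobutenone may decompose before the crowded 6π closure takes place. Fallback, a classical assembly of ring A by Friedel–Crafts benzylation, setting out from 4, 7, 8 and 11 and coming back to the route at 33: acetylation of 4 (AcCl, AlCl3) should give 3-acetyl-2,6-dihydroxy-4-methoxy-5-methylbenzaldehyde F1, benzylation (BnBr, K2CO3, DMF) 3-acetyl-2,6-bis(benzyloxy)-4-methoxy-5-methylbenzaldehyde F2, and NaBH4 at low temperature the ring A benzylic alcohol 1-[2,4-bis(benzyloxy)-3-(hydroxymethyl)-6-methoxy-5-methylphenyl]ethan-1-one F3. Acylation of 8 with 11 (AlCl3) gives (2R)-2-methyl-1-(2,4,6-trihydroxyphenyl)butan-1-one F4. Acid-catalysed benzylation of excess F4 with 7 gives the ring C–ring B diarylmethane F5, a second benzylation with F3 gives the trimer with four benzyl ethers F6, and hydrogenolysis (H2, Pd/C) gives 33.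

2. Step 13. The alkoxy exchange may stall at equilibrium, or the acid and alcohol may cleave the strained four-membered vinylogous ester. Fallback, direct cycloaddition with the benzyl ynol ether, setting out from 16 and coming back at 21: benzyl alcohol and trichloroethylene (KH, THF) should give benzyl (E)-1,2-dichlorovinyl ether F7; n-BuLi (2 equiv, −78 °C) followed by methanol at −78 °C gives benzyloxyethyne F8, which is kept cold; ketene 19, generated from 16 as in step 12, is trapped by F8 below room temperature to give 21 without the ethoxy compound.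

3. Step 17. Transmetalation at a carbon flanked by two alkoxy groups may be slower than protodeiodination, returning 29. Fallback, Friedel–Crafts acetylation, setting out from 29 and coming back at 32: AcCl and SnCl4 in CH2Cl2 at −78 °C should acylate C5', the only open carbon and para to the free phenol, at a temperature low enough to spare the benzyl ethers; no new compound is made on the way.

**Further compounds**

F1 | step 15 | 3-acetyl-2,6-dihydroxy-4-methoxy-5-methylbenzaldehyde | O=Cc1c(O)c(C)c(OC)c(C(C)=O)c1O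
F2 | step 15 | 3-acetyl-2,6-bis(benzyloxy)-4-methoxy-5-methylbenzaldehyde | O=Cc1c(OCc2ccccc2)c(C)c(OC)c(C(C)=O)c1OCc1ccccc1
F3 | step 15 | 1-[2,4-bis(benzyloxy)-3-(hydroxymethyl)-6-methoxy-5-methylphenyl]ethan-1-one | OCc1c(OCc2ccccc2)c(C)c(OC)c(C(C)=O)c1OCc1ccccc1
F4 | step 15 | (2R)-2-methyl-1-(2,4,6-trihydroxyphenyl)butan-1-one | CC[C@@H](C)C(=O)c1c(O)cc(O)cc1O
F5 | step 15 | (2R)-1-{3-[(ArB)methyl]-2,4,6-trihydroxyphenyl}-2-methylbutan-1-one | CC[C@@H](C)C(=O)c1c(O)cc(O)c(Cc2c(OCc3ccccc3)c(C)c(OC)c(C(=O)C(C)C)c2OCc2ccccc2)c1O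
F6 | step 15 | (2R)-1-{3-[(3-acetyl-2,6-bis(benzyloxy)-4-methoxy-5-methylphenyl)methyl]-5-[(ArB)methyl]-2,4,6-trihydroxyphenyl}-2-methylbutan-1-one | CC[C@@H](C)C(=O)c1c(O)c(Cc2c(OCc3ccccc3)c(C)c(OC)c(C(C)=O)c2OCc2ccccc2)c(O)c(Cc2c(OCc3ccccc3)c(C)c(OC)c(C(=O)C(C)C)c2OCc2ccccc2)c1O
F7 | step 13 | benzyl (E)-1,2-dichlorovinyl ether | Cl/C=C(/Cl)OCc1ccccc1
F8 | step 13 | benzyloxyethyne | C#COCc1ccccc1
F0 | step 17 | none | none
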